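**Assumption:** the target is read as (2S)-5,7,2'-trihydroxy-8-prenyl-5'-(1,1-dimethylallyl)flavanone, as parsed from the SMILES. Ethyl (R)-3-hydroxy-3-phenylpropanoate is taken to be available at ≥98% ee.

## Retrosynthetic overview
1. The target comes from global MOM removal of protected chromanone **20**. Ring C is closed last, by intramolecular Friedel–Crafts acylation of acid **19**. Regiochemistry is fixed because the only ortho site of the aryl ether that is free of prenyl is the one that reacts.
2. Acid **19** comes from a Mitsunobu coupling, with inversion, of prenylphenol **8** and chiral benzylic alcohol **16**. The C2 stereocentre is the carbinol of the purchased (R)-β-hydroxy ester **9**.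
3. Ring B is built from **9** by ortho-hydroxylation, para-bromination and an α-selective Suzuki coupling with prenyl-Bpin, which gives the reverse prenyl group.
4. Ring A, prenylphenol **8**, comes from phloroglucinol. The key step is an aromatic Claisen [3,3] rearrangement of an allyl ether, followed by cross-metathesis with 2-methyl-2-butene.
5. Rings A and B are assembled and decorated first, and the pyranone ring C is formed last.

## Route

**Step 1**
Reactants: 1 phloroglucinol; 2 chloromethyl methyl ether (MOMCl)
Product: 3 3,5-bis(methoxymethoxy)phenol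
Conditions: MOMCl (2.0 equiv), DIPEA, THF, 0 °C → rt; bis-ether separated chromatographically from mono- and tri-ethers
Reagents that add atoms: MOMCl, COCCl
Why: Phloroglucinol is C3-symmetric, so the bis-protected phenol is a single regioisomer, and MOM ethers allow one mild global deprotection at the end (Williamson-type protection; the yield is statistical).

**Step 2**
Reactants: 3 3,5-bis(MOM-oxy)phenol; 4 allyl bromide
Product: 5 1-allyloxy-3,5-bis(methoxymethoxy)benzene
Conditions: K2CO3, acetone, reflux
Reagents that add atoms: allyl bromide, C=CCBr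
Why: The single free phenol undergoes a simple Williamson O-allylation to give the Claisen substrate.

**Step 3 (key step)**
Reactants: 5 aryl allyl ether
Product: 6 2-allyl-3,5-bis(methoxymethoxy)phenol
Conditions: N,N-diethylaniline, 195 °C (sealed tube or microwave), 3 h
Reagents that add atoms: none
Why: In this aromatic Claisen [3,3] rearrangement the two ortho carbons are equivalent, since each is flanked by OMOM and O-allyl. That gives one regioisomer and frees the phenol next to the new allyl group.

**Step 4**
Reactants: 6 allyl phenol; 7 2-methyl-2-butene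
Product: 8 2-(3-methylbut-2-enyl)-3,5-bis(methoxymethoxy)phenol
Conditions: Grubbs II (5 mol%), 1,4-benzoquinone (10 mol%), 2-methyl-2-butene (20 equiv), CH2Cl2, 40 °C
Reagents that add atoms: 2-methyl-2-butene, CC=C(C)C
Why: Cross-metathesis with a trisubstituted alkene converts the terminal allyl group to prenyl, and the quinone suppresses Ru–H isomerisation.

**Step 5**
Reactants: 9 ethyl (R)-3-hydroxy-3-phenylpropanoate; 10 hydrogen peroxide (supplied as NaBO3·4H2O)
Product: 11 ethyl (R)-3-hydroxy-3-(2-hydroxyphenyl)propanoate
Conditions: (i) Et2SiH2, [Ir(cod)OMe]2, THF, 25 °C; (ii) HBpin, [Ir(cod)OMe]2/Me4phen, norbornene, THF, 80 °C; (iii) NaBO3·4H2O, THF/H2O, 25 °C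
Reagents that add atoms: hydrogen peroxide (as perborate), OO
Why: Hydroxyl-directed (hydrido-silyl ether) Ir-catalysed ortho C–H borylation followed by oxidation installs the 2'-OH, and the carbinol C–O bond is never touched, so the (R) centre is kept.

**Step 6**
Reactants: 11 phenol; 12 N-bromosuccinimide
Product: 13 ethyl (R)-3-(5-bromo-2-hydroxyphenyl)-3-hydroxypropanoate
Conditions: NBS (1.0 equiv), CH2Cl2, −20 → 0 °C
Reagents that add atoms: NBS, O=C1CCC(=O)N1Br
Why: Electrophilic bromination of a phenol with free ortho and para positions occurs para to OH, which is C5' and the position needed for the reverse prenyl group.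

**Step 7**
Reactants: 13 bromophenol; 2 MOMCl
Product: 14 ethyl (R)-3-(5-bromo-2-(methoxymethoxy)phenyl)-3-hydroxypropanoate
Conditions: MOMCl (1.2 equiv), K2CO3, acetone, 25 °C
Reagents that add atoms: MOMCl, COCCl
Why: Under weak base only the phenoxide is alkylated, so the secondary benzylic alcohol is left free for the Mitsunobu step.

**Step 8**
Reactants: 14 aryl bromide; 15 prenyl-Bpin
Product: 16 ethyl (R)-3-(5-(2-methylbut-3-en-2-yl)-2-(methoxymethoxy)phenyl)-3-hydroxypropanoate
Conditions: Pd2(dba)3 (1 mol%), bulky biaryl-phosphine ligand for α-selective allyl–aryl coupling (4 mol%), K3PO4, prenyl-Bpin (1.5 equiv), THF/H2O, 50 °C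
Reagents that add atoms: prenyl-Bpin, CC(C)=CCB1OC(C)(C)C(C)(C)O1
Why: Ligand-controlled Suzuki–Miyaura coupling of a 3,3-disubstituted allylboronate reacts at the α-carbon (SE2′), giving the 1,1-dimethylallyl (reverse-prenyl) arene.

**Step 9**
Reactants: 8 prenylphenol; 16 (R)-benzylic alcohol
Product: 17 ethyl (S)-3-aryloxy-3-arylpropanoate (aryloxy = 2-prenyl-3,5-bis(MOM-oxy)phenoxy; aryl = 5-(1,1-dimethylallyl)-2-(MOM-oxy)phenyl)
Conditions: PPh3 (1.5 equiv), DIAD (1.5 equiv), toluene/THF, 0 °C → rt
Reagents that add atoms: none
Why: Mitsunobu etherification proceeds by SN2 inversion, so the (R)-alcohol gives the (S)-aryl ether and sets the C2 configuration of the target.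

**Step 10**
Reactants: 17 ester; 18 lithium hydroxide
Product: 19 (S)-3-aryloxy-3-arylpropanoic acid
Conditions: LiOH·H2O (3 equiv), THF/H2O (3:1), 0 °C, 2 h; then aq. citric acid to pH ~4
Reagents that add atoms: lithium hydroxide, [Li+].[OH-]
Why: Cold saponification gives the free acid for cyclisation without touching the MOM ethers or the two alkenes, and the stereocentre is not involved.

**Step 11**
Reactants: 19 acid
Product: 20 (2S)-5,7,2'-tris(MOM-oxy)-8-prenyl-5'-(1,1-dimethylallyl)flavanone
Conditions: TFAA (5 equiv), CH2Cl2, 0 °C → rt (TfOH, 5 mol%, only if sluggish)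
Reagents that add atoms: none
Why: Intramolecular Friedel–Crafts acylation of the highly nucleophilic trioxygenated ring closes the chromanone at the only free ortho carbon (C2 carries prenyl), and ring B is too deactivated at C6' to form the competing indanone.

**Step 12**
Reactants: 20 tris-MOM flavanone
Product: 21 target, (2S)-5,7,2'-trihydroxy-8-(3-methylbut-2-enyl)-5'-(2-methylbut-3-en-2-yl)flavanone
Conditions: 3 M HCl, MeOH, 40 °C, 3 h
Reagents that add atoms: none
Why: Acidolysis of the three MOM acetals releases the phenols, and the flavanone C2 centre is stable to dilute acid, unlike to base, so no ring-opening or racemisation occurs.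

## Compound list
1 | phloroglucinol | Oc1cc(O)cc(O)c1 | starting material
2 | chloromethyl methyl ether | COCCl | starting material (reagent)
3 | 3,5-bis(methoxymethoxy)phenol | COCOc1cc(O)cc(OCOC)c1 | intermediate
4 | allyl bromide | C=CCBr | starting material (reagent)
5 | 1-allyloxy-3,5-bis(methoxymethoxy)benzene | C=CCOc1cc(OCOC)cc(OCOC)c1 | intermediate
6 | 2-allyl-3,5-bis(methoxymethoxy)phenol | C=CCc1c(O)cc(OCOC)cc1OCOC | intermediate
7 | 2-methyl-2-butene | CC=C(C)C | starting material (reagent)
8 | 2-prenyl-3,5-bis(methoxymethoxy)phenol | CC(C)=CCc1c(O)cc(OCOC)cc1OCOC | intermediate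
9 | ethyl (R)-3-hydroxy-3-phenylpropanoate | CCOC(=O)C[C@@H](O)c1ccccc1 | starting material (chiral)
10 | hydrogen peroxide (as sodium perborate) | OO | starting material (reagent)
11 | ethyl (R)-3-hydroxy-3-(2-hydroxyphenyl)propanoate | CCOC(=O)C[C@@H](O)c1ccccc1O | intermediate
12 | N-bromosuccinimide | O=C1CCC(=O)N1Br | starting material (reagent)
13 | ethyl (R)-3-(5-bromo-2-hydroxyphenyl)-3-hydroxypropanoate | CCOC(=O)C[C@@H](O)c1cc(Br)ccc1O | intermediate
14 | ethyl (R)-3-(5-bromo-2-(methoxymethoxy)phenyl)-3-hydroxypropanoate | CCOC(=O)C[C@@H](O)c1cc(Br)ccc1OCOC | intermediate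
15 | prenyl-Bpin | CC(C)=CCB1OC(C)(C)C(C)(C)O1 | starting material (reagent)
16 | ethyl (R)-3-hydroxy-3-[5-(2-methylbut-3-en-2-yl)-2-(methoxymethoxy)phenyl]propanoate | CCOC(=O)C[C@@H](O)c1cc(C(C)(C)C=C)ccc1OCOC | intermediate
17 | ethyl (S)-3-aryloxy-3-arylpropanoate | CCOC(=O)C[C@H](Oc1c(CC=C(C)C)c(OCOC)cc(OCOC)c1)c1cc(C(C)(C)C=C)ccc1OCOC | intermediate
18 | lithium hydroxide | [Li+].[OH-] | starting material (reagent)
19 | (S)-3-aryloxy-3-arylpropanoic acid | OC(=O)C[C@H](Oc1c(CC=C(C)C)c(OCOC)cc(OCOC)c1)c1cc(C(C)(C)C=C)ccc1OCOC | intermediate
20 | (2S)-tris-MOM-protected flavanone | O=C1C[C@@H](c2cc(C(C)(C)C=C)ccc2OCOC)Oc2c(CC=C(C)C)c(OCOC)cc(OCOC)c12 | intermediate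
21 | target | C=CC(C)(C)c1ccc(O)c([C@@H]2CC(=O)c3c(O)cc(O)c(CC=C(C)C)c3O2)c1 | target

## Summary
Total steps: 12. Longest linear sequence: 8 steps, either from **1** or from **9**.

Three steps most likely to fail:
1. **Step 9 (Mitsunobu).** The electron-rich ortho-alkoxy benzylic alcohol may ionise, which would racemise the centre, or eliminate to the cinnamate. Fallback: use the (S)-enantiomer of **16** and form the aryl ether by retentive O-arylation of its alkoxide with an A-ring diaryliodonium salt, so the carbinol C–O bond is never broken.
2. **Step 11 (Friedel–Crafts closure).** The acid could ionise the benzylic ether, racemise the centre, or cyclise the prenyl group onto a phenol. Fallback: go ketone-first. Make the Weinreb amide of **16**, add the A-ring aryllithium (directed lithiation of the O-carbamate of **8** at C6), then close the ring by intramolecular Mitsunobu inversion, which avoids strong acid.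
3. **Step 5 (Ir-directed ortho-hydroxylation).** This is a less precedented substrate, since it carries a β-hydroxy ester. Fallback: use alkoxide-directed ortho-lithiation and B(OMe)3 then oxidation on the mono-TBS ether of (R)-1-phenylpropane-1,3-diol. The primary alcohol is then oxidised to the acid before the Friedel–Crafts step.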